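**Retrosynthetic overview**
- The target comes from the tris-MOM isoflavone by acid removal of three MOM ethers; the isoflavone comes from a 3-aryl-3-hydroxychroman-4-one by dehydration across C2–C3.
- Key disconnection C3–C4: an intramolecular carbene-catalysed crossed aldehyde–ketone benzoin reaction, in which the ring-A aldehyde carbon reacts as an acyl anion equivalent on the ring-B aryl ketone. This closes ring C, the only ring made; rings A and B are bought as arenes.
- The keto-aldehyde comes from O-alkylation of a ring-A salicylaldehyde with a ring-B chloromethyl ketone.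
- The ring-B chloromethyl ketone comes from two successive site-selective Br–Li exchanges on a dibromocatechol bis-MOM ether (prenyl bromide first, chloroacetyl Weinreb amide second); the catechol comes from Dakin oxidation of a commercial dibromosalicylaldehyde.
- The ring-A partner comes from selective mono-MOM protection of a commercial dihydroxy(methoxy)benzaldehyde.

Assumption: the target has no stereocentre, so it is made as the single achiral compound shown; the racemic centre of the benzoin adduct is erased by the dehydration. Both starting materials are taken as catalogue compounds. MOM = methoxymethyl.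

**Step 1**
Reactants: 1 3,5-dibromo-2-hydroxybenzaldehyde
Product: 3 3,5-dibromobenzene-1,2-diol, via aryl formate 2 (not isolated)
Conditions: 30% H2O2 (1.3 equiv), NaOH (2.2 equiv), H2O/THF, 0 °C → rt; then HCl (aq)
Reagents that add atoms: hydrogen peroxide, OO
Why: Dakin oxidation, in which the hydroperoxide adduct of the aldehyde undergoes aryl migration assisted by the ortho phenoxide to give aryl formate 2, which hydroxide saponifies in the same flask to the catechol.

**Step 2**
Reactants: 3 3,5-dibromobenzene-1,2-diol
Product: 4 1,5-dibromo-2,3-bis(methoxymethoxy)benzene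
Conditions: MOMCl (2.6 equiv), i-Pr2NEt (3 equiv), CH2Cl2, 0 °C → rt
Reagents that add atoms: chloromethyl methyl ether (MOMCl), COCCl
Why: Twofold Williamson-type O-alkylation (SN2 at the very reactive α-chloro ether) of both phenols, giving MOM groups that later stabilise the ortho aryllithium and come off together in mild acid at the end.

**Step 3**
Reactants: 4 1,5-dibromo-2,3-bis(methoxymethoxy)benzene
Product: 6 5-bromo-1,2-bis(methoxymethoxy)-3-(3-methylbut-2-en-1-yl)benzene, via aryllithium 5 (not isolated)
Conditions: n-BuLi (1.05 equiv), THF, −78 °C; then CuBr·SMe2 (10 mol%), prenyl bromide (1.3 equiv), −78 → 0 °C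
Reagents that add atoms: prenyl bromide (1-bromo-3-methylbut-2-ene), CC(C)=CCBr
Why: Bromine–lithium exchange is selective for the bromine ortho to the OMOM group because that aryllithium is stabilised by chelation and by the inductive effect of oxygen, and copper-catalysed allylic substitution then takes place at the unhindered CH2 end of prenyl bromide (SN2) to give the linear prenyl arene.

**Step 4**
Reactants: 6 5-bromo-1,2-bis(methoxymethoxy)-3-(3-methylbut-2-en-1-yl)benzene
Product: 9 2-chloro-1-[3,4-bis(methoxymethoxy)-5-(3-methylbut-2-en-1-yl)phenyl]ethan-1-one, via aryllithium 7 (not isolated), via lithium hemiaminal 8 (not isolated)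
Conditions: n-BuLi (1.1 equiv), THF, −78 °C; 2-chloro-N-methoxy-N-methylacetamide (1.3 equiv), −78 → −20 °C; sat. NH4Cl (aq)
Reagents that add atoms: 2-chloro-N-methoxy-N-methylacetamide, CON(C)C(=O)CCl
Why: Second bromine–lithium exchange followed by Weinreb ketone synthesis, in which the chelated tetrahedral adduct 8 cannot collapse before the quench, so a single acyl transfer gives the chloromethyl ketone without over-addition or attack at the C–Cl bond.

**Step 5**
Reactants: 10 2,4-dihydroxy-6-methoxybenzaldehyde
Product: 11 2-hydroxy-6-methoxy-4-(methoxymethoxy)benzaldehyde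
Conditions: MOMCl (1.1 equiv), i-Pr2NEt (1.5 equiv), CH2Cl2, 0 °C
Reagents that add atoms: chloromethyl methyl ether (MOMCl), COCCl
Why: Chemoselective Williamson-type O-alkylation, because the 4-hydroxyl is free and the more acidic one, whereas the 2-hydroxyl is tied up in a hydrogen bond to the aldehyde and is left for the coupling.

**Step 6**
Reactants: 9 2-chloro-1-[3,4-bis(methoxymethoxy)-5-(3-methylbut-2-en-1-yl)phenyl]ethan-1-one; 11 2-hydroxy-6-methoxy-4-(methoxymethoxy)benzaldehyde (1.05 equiv)
Product: 13 rac-3-[3,4-bis(methoxymethoxy)-5-(3-methylbut-2-en-1-yl)phenyl]-3-hydroxy-5-methoxy-7-(methoxymethoxy)chroman-4-one, via keto-aldehyde 12 (not isolated)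
Conditions: K2CO3 (2 equiv), KI (10 mol%), MeCN, 40 °C until 9 is consumed; then 2-(pentafluorophenyl)-6,7-dihydro-5H-pyrrolo[2,1-c][1,2,4]triazol-2-ium tetrafluoroborate (15 mol%), Ar, rt → 40 °C
Reagents that add atoms: none
Why: Williamson etherification gives keto-aldehyde 12, and the N-heterocyclic carbene then converts the ring-A aldehyde into a Breslow intermediate (acyl anion equivalent) that adds to the tethered aryl ketone in a 6-exo intramolecular crossed aldehyde–ketone benzoin reaction, forming the C3–C4 bond and ring C, with the new C3 stereocentre formed racemic and removed in step 7.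

**Step 7**
Reactants: 13 rac-3-[3,4-bis(methoxymethoxy)-5-(3-methylbut-2-en-1-yl)phenyl]-3-hydroxy-5-methoxy-7-(methoxymethoxy)chroman-4-one
Product: 15 glisoflavone, via tris-MOM isoflavone 14 (not isolated)
Conditions: SOCl2 (1.5 equiv), pyridine, CH2Cl2, 0 °C; concentrate; then 3 M HCl in MeOH, 40 °C
Reagents that add atoms: none
Why: Dehydration of the tertiary α-ketol through its chlorosulfite (E2, the only β-hydrogens are on C2) gives the conjugated 4-pyranone 14, and acid-catalysed acetal methanolysis then removes the three MOM groups while the aryl methyl ether and the prenyl alkene are untouched under these mild conditions.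

**Compound list**
1 | 3,5-dibromo-2-hydroxybenzaldehyde | O=Cc1cc(Br)cc(Br)c1O | starting material
2 | 3,5-dibromo-2-hydroxyphenyl formate | O=COc1cc(Br)cc(Br)c1O | intermediate
3 | 3,5-dibromobenzene-1,2-diol | Oc1cc(Br)cc(Br)c1O | intermediate
4 | 1,5-dibromo-2,3-bis(methoxymethoxy)benzene | COCOc1cc(Br)cc(Br)c1OCOC | intermediate
5 | [5-bromo-2,3-bis(methoxymethoxy)phenyl]lithium | [Li]c1cc(Br)cc(OCOC)c1OCOC | intermediate
6 | 5-bromo-1,2-bis(methoxymethoxy)-3-(3-methylbut-2-en-1-yl)benzene | COCOc1cc(Br)cc(CC=C(C)C)c1OCOC | intermediate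
7 | [3,4-bis(methoxymethoxy)-5-(3-methylbut-2-en-1-yl)phenyl]lithium | [Li]c1cc(CC=C(C)C)c(OCOC)c(OCOC)c1 | intermediate
8 | lithium 1-[3,4-bis(methoxymethoxy)-5-(3-methylbut-2-en-1-yl)phenyl]-2-chloro-1-[methoxy(methyl)amino]ethan-1-olate (tetrahedral Weinreb adduct) | [Li]OC(CCl)(N(C)OC)c1cc(CC=C(C)C)c(OCOC)c(OCOC)c1 | intermediate
9 | 2-chloro-1-[3,4-bis(methoxymethoxy)-5-(3-methylbut-2-en-1-yl)phenyl]ethan-1-one | COCOc1cc(C(=O)CCl)cc(CC=C(C)C)c1OCOC | intermediate
10 | 2,4-dihydroxy-6-methoxybenzaldehyde | COc1cc(O)cc(O)c1C=O | starting material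
11 | 2-hydroxy-6-methoxy-4-(methoxymethoxy)benzaldehyde | COCOc1cc(O)c(C=O)c(OC)c1 | intermediate
12 | 2-{2-[3,4-bis(methoxymethoxy)-5-(3-methylbut-2-en-1-yl)phenyl]-2-oxoethoxy}-6-methoxy-4-(methoxymethoxy)benzaldehyde | COCOc1cc(OC)c(C=O)c(OCC(=O)c2cc(CC=C(C)C)c(OCOC)c(OCOC)c2)c1 | intermediate
13 | rac-3-[3,4-bis(methoxymethoxy)-5-(3-methylbut-2-en-1-yl)phenyl]-3-hydroxy-5-methoxy-7-(methoxymethoxy)chroman-4-one (racemic at C3) | COCOc1cc(OC)c2c(c1)OCC(O)(c1cc(CC=C(C)C)c(OCOC)c(OCOC)c1)C2=O | intermediate
14 | 3-[3,4-bis(methoxymethoxy)-5-(3-methylbut-2-en-1-yl)phenyl]-5-methoxy-7-(methoxymethoxy)-4H-chromen-4-one | COCOc1cc(OC)c2c(c1)occ(-c1cc(CC=C(C)C)c(OCOC)c(OCOC)c1)c2=O | intermediate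
15 | glisoflavone, 3-[3,4-dihydroxy-5-(3-methylbut-2-en-1-yl)phenyl]-7-hydroxy-5-methoxy-4H-chromen-4-one (achiral) | COc1cc(O)cc2occ(-c3cc(O)c(O)c(CC=C(C)C)c3)c(=O)c12 | target

**Totals**
Total step count: 7. Longest linear sequence: 6 (steps 1, 2, 3, 4, 6, 7); step 5 is a one-step side branch.

**Three steps most likely to fail**

Step 6 (one-pot etherification and benzoin cyclisation). The aldehyde is flanked by two alkoxy groups and is electron-rich, so Breslow intermediate formation may be slow. The keto-aldehyde can also divert by base-mediated aldol condensation to a 2-aroylbenzofuran. The fallback abandons the benzoin closure for a cross-coupling: it sets out from 6 and comes back to the route at 14. Bromide 6 is lithiated (n-BuLi, −78 °C, through aryllithium 7) and quenched with 2-isopropoxy-4,4,5,5-tetramethyl-1,3,2-dioxaborolane to give 2-[3,4-bis(methoxymethoxy)-5-(3-methylbut-2-en-1-yl)phenyl]-4,4,5,5-tetramethyl-1,3,2-dioxaborolane F2. In parallel, commercial 2',4'-dihydroxy-6'-methoxyacetophenone is mono-protected (MOMCl, i-Pr2NEt) to 1-[2-hydroxy-6-methoxy-4-(methoxymethoxy)phenyl]ethan-1-one F3. This is condensed with N,N-dimethylformamide dimethyl acetal to (E)-3-(dimethylamino)-1-[2-hydroxy-6-methoxy-4-(methoxymethoxy)phenyl]prop-2-en-1-one F4, and cyclised with I2/pyridine to 3-iodo-5-methoxy-7-(methoxymethoxy)-4H-chromen-4-one F5. Suzuki–Miyaura coupling of F2 with F5 (Pd(dppf)Cl2, K2CO3, dioxane/H2O, 80 °C) gives 14, which is carried to 15 by the methanolic HCl stage of step 7.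

Step 7 (dehydration and global deprotection). The chlorosulfite may give substitution or α-ketol rearrangement instead of clean elimination, and the acid stage could cyclise the prenyl group onto the neighbouring phenol. The fallback reverses the order and changes the elimination mechanism: it sets out from 13 and comes back at 15. Compound 13 is treated directly with TsOH·H2O in MeOH at 50 °C. MOM cleavage comes first and gives rac-3-[3,4-dihydroxy-5-(3-methylbut-2-en-1-yl)phenyl]-3,7-dihydroxy-5-methoxychroman-4-one F6. Its free 4'-hydroxyl then assists ionisation at C3 (quinone-methide-type cation), and loss of a C2 proton gives 15 without any activating reagent.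

Step 3 (site-selective exchange and prenylation). The exchange could be incompletely selective, and the allylic substitution could give some reverse-prenyl (SN2') product or homocoupling. The fallback removes the regiochemical question of the allylic step: it sets out from 4 and comes back at 6. The same exchange is run, but aryllithium 5 is quenched with allyl bromide (both ends give the same product) to give 5-bromo-1,2-bis(methoxymethoxy)-3-(prop-2-en-1-yl)benzene F1. Cross-metathesis of F1 with 2-methylbut-2-ene (as solvent, second-generation Grubbs catalyst, 40 °C) then gives 6.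

**Further compounds**
F1 | step 3 | 5-bromo-1,2-bis(methoxymethoxy)-3-(prop-2-en-1-yl)benzene | COCOc1cc(Br)cc(CC=C)c1OCOC
F2 | step 6 | 2-[3,4-bis(methoxymethoxy)-5-(3-methylbut-2-en-1-yl)phenyl]-4,4,5,5-tetramethyl-1,3,2-dioxaborolane | COCOc1cc(B2OC(C)(C)C(C)(C)O2)cc(CC=C(C)C)c1OCOC
F3 | step 6 | 1-[2-hydroxy-6-methoxy-4-(methoxymethoxy)phenyl]ethan-1-one | COCOc1cc(O)c(C(C)=O)c(OC)c1
F4 | step 6 | (E)-3-(dimethylamino)-1-[2-hydroxy-6-methoxy-4-(methoxymethoxy)phenyl]prop-2-en-1-one | COCOc1cc(O)c(C(=O)/C=C/N(C)C)c(OC)c1
F5 | step 6 | 3-iodo-5-methoxy-7-(methoxymethoxy)-4H-chromen-4-one | COCOc1cc(OC)c2c(c1)occ(I)c2=O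
F6 | step 7 | rac-3-[3,4-dihydroxy-5-(3-methylbut-2-en-1-yl)phenyl]-3,7-dihydroxy-5-methoxychroman-4-one | COc1cc(O)cc2c1C(=O)C(O)(c1cc(O)c(O)c(CC=C(C)C)c1)CO2
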